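# Proposed synthesis of [(1S,2R,3S,4R,5R,6S)-2,3-diacetoxy-4,5-dihydroxy-7-oxabicyclo[4.1.0]heptan-1-yl]methyl benzoate from D-gulono-1,4-lactone

**Ring numbering.** C1 is the oxirane carbon bearing C7H2OBz, C2 and C3 are the CHOAc carbons, C4 and C5 the CHOH carbons, C6 the oxirane CH. The α face is the face of the oxirane oxygen in the target; the β face carries C7.

**Compound numbering.**
- Chain series: 1 D-gulono-1,4-lactone, 3 diacetonide, 4 diol lactone, 6 bis-TES lactone, 8 hydroxy N-methoxy-N-methylamide, 10 its TBS ether, 13 stannane, 14 lithium reagent, 15 ketone, 16 keto-aldehyde.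
- Ring series: 17 cyclitol diol, 18 triol, 20 diacetate, 21 C7 alcohol, 23 benzoate, 24 C1,C5,C6-triol, 27 cyclic sulfite, 28 cyclic sulfate, 29 epoxy sulfate salt, 30 silylated epoxy alcohol, 31 target.
- Reagents that put atoms into products: 2, 5, 7, 9, 11, 12, 19, 22, 25, 26.

## Analysis of the target

The target 31 is a cyclohexane in which every ring carbon carries oxygen: an oxirane spanning C1 and C6, acetates on C2 and C3, free hydroxyls on C4 and C5, and a benzoyloxymethyl group (C7) on the quaternary C1. The six contiguous stereocentres are (1S,2R,3S,4R,5R,6S). In face terms the oxirane oxygen and O2 and O4 are α, while O3, O5 and C7 are β, so O1/O2 are cis and the pairs 2,3, 3,4 and 4,5 are trans. The sensitive groups are the trisubstituted oxirane, which is open to acid and nucleophiles, and three esters of two kinds. These esters sit next to free or transiently free hydroxyls and can migrate under base, so the last steps have to be neutral or mildly acidic. The difficulty lies less in forming the ring than in placing six oxygens with the right relative and absolute configuration, in three different acylation states, around a quaternary centre. The plan rests on one observation: if the oxirane is opened in thought at C6 with inversion, O6 becomes β, and the sequence O6 β, O5 β, O4 α, O3 β along C6–C5–C4–C3 is the pattern of C2–C5 of D-gulonic acid. Ring atoms C1, C6, C5, C4, C3, C2 then correspond to gulonic C1 to C6, and the two remaining oxygens, O1 and O2, form a cis-diol across the C1–C2 bond that lies anti to both O6 and O3. The C1–C2 bond is therefore the ring bond to make, by reductive coupling of a C1 ketone with a C2 aldehyde.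

## Retrosynthetic reasoning

**Oxirane (C6–O1 bond).** The target 31 comes from its O4-silyl ether 30 by desilylation. In 30 the C6–O1 bond is cut, which leads to the cyclic sulfate 28 on O5/O6 with a free tertiary hydroxyl on C1. This cut is chosen because in the chair of 28 that puts C7, O2, O3, O4 and O5 equatorial, O1 and the C6–O bond are the only axial substituents and are antiperiplanar. The C1 oxygen can attack only C6, so no selective sulfonylation of one secondary hydroxyl is needed, and the sulfate ester left on O5 hydrolyses to the C5 hydroxyl of the target. The sulfate 28 comes from triol 24, and 24 from acetonide 23.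

**Ester pattern.** Benzoate 23 goes back through alcohol 21 and PMB ether 20 to triol 18 and the ring-closure product 17. The esters are put on after the ring is made, because the ring-forming step and the organolithium step before it tolerate only ethers. The order follows from the protecting groups: the TES ether on O3 comes off first, O2 and O3 are acetylated together (the tertiary O1 does not react), then the PMB ether on O7 is exchanged for benzoate. The TBS ether on O4 stays until the end so that O4 cannot enter the cyclic sulfate.

**Ring closure (C1–C2 bond).** In 17 the C1–C2 bond is cut, giving the open-chain keto-aldehyde 16. This is the only ring bond whose two carbons are not sugar stereocentres and whose two oxygens are cis. Cutting it leaves a chain in which all four remaining stereocentres are bought. The forward step has to form the quaternary carbinol and the secondary carbinol as a cis-diol on the α face.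

**Aldehyde and C7.** Aldehyde 16 arises from ketone 15 by oxidising the primary TES ether directly. Ketone 15 is cut at C1–C7 into the N-methoxy-N-methylamide 10 and the alkoxymethyllithium 14, made from stannane 13. C7 thus enters as a nucleophile carrying its own protected oxygen, and the ketone appears only two steps before the key step.

**Oxygen differentiation on the sugar.** Amide 10 comes from hydroxy amide 8, and 8 from lactone 6 by ring opening. The lactone ring hides O4 until it is opened, so O4 is then the only free hydroxyl and takes the TBS group. Lactone 6 comes from diol 4, obtained from diacetonide 3 and thus from 1. The terminal diol is released and silylated while C1 is still a lactone. A free hydroxyl on gulonic C5 (the future O3) next to a C1 ketone would close to a six-membered hemiketal, and silylation would then not reliably give the open-chain bis-silyl ether.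

**Stannane.** Compound 13 is made by etherification of alcohol 11 with iodide 12.

## Alternatives that were turned down

**Alternative 1:** This plan cuts the C1–O and C2–O bonds and goes back to benzoic acid A1. In the forward direction whole cells of a Ralstonia eutropha mutant, which has the benzoate dioxygenase but lacks the diol dehydrogenase, would oxidise A1 to (1S,2R)-1,2-dihydroxycyclohexa-3,5-diene-1-carboxylic acid A2.
- For it: A2 holds all seven carbons, the quaternary C1 with O1 and the carbon that becomes C7, and the cis C2 hydroxyl. Both centres have the configuration of the target (O1 and O2 α, carboxyl β). It is obtained in one step from an achiral bulk chemical without protecting groups.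
- Against it: C3 to C6 of A2 are a diene that must be oxidised four times with site and face control (O3 β, O4 α, O5 β, and the C6–O1 bond on the α face). The last of these needs a β-oxirane or β leaving group at C6, the opposite of what the C1 and C2 hydroxyls would direct. The two double bonds differ little, A2 re-aromatises by loss of water under acid, and neither the strain nor A2 is a stock item.
- Comparison: this plan is clearly shorter, and it sets the quaternary centre with the selectivity of an enzyme; on both points it is stronger. The gulonolactone plan offers instead four purchased stereocentres, two more from one step whose sense is argued from two reinforcing neighbours, and an individual protecting group on every oxygen, so the triester pattern needs no late selectivity.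

**Alternative 2:** This plan cuts the C1–O and C4–O bonds and goes back to the trans-diacetoxy diene A3, [5,6-diacetoxycyclohexa-1,3-dien-1-yl]methyl benzoate with the C2 and C3 configuration of the target. Singlet oxygen (tetraphenylporphyrin, light, O2) would add across C1 and C4 to give the bicyclic endoperoxide A4.
- For it: the two oxygens arrive cis, as O1 and O4 are in the target (both α). The ester pattern is already complete in A3. Rearrangement of A4 to the syn-bis-oxirane A5 and hydrolytic opening of the C4–C5 oxirane at C5 would finish the synthesis in three steps from A3.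
- Against it: the α face of A3 is flanked by the C2 acetoxy group next to the C1 terminus and the β face by the C3 acetoxy group next to the C4 terminus, so the facial bias is weak and its sense uncertain. In A5 water must open one of two oxiranes and only at C5; attack at C4 gives the other trans-diol, and the C1–C6 oxirane competes. A3 is not commercial and needs an enantioselective synthesis of its own, and as a cyclohexadiene with allylic esters it aromatises readily.
- Comparison: after A3 this plan is shorter. Its key step, however, builds no skeleton and no absolute configuration, and two selectivities are not secured by structure. In the chosen plan the oxirane site is fixed by construction.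

**Alternative 3:** This plan cuts the C6–O1 bond in the Payne sense and goes back to the meso bis-epoxyquinol A6 (C4 ketone, oxiranes on C2–C3 and C5–C6, both anti to the C1 hydroxyl). One enantiomer of N,N'-bis(3,5-di-tert-butylsalicylidene)-1,2-cyclohexanediaminocobalt triflate (trivalent cobalt) would activate one enantiotopic oxirane, and the C1 hydroxyl would attack C6 to give A7, with the C1–C6 oxirane, the C5 hydroxyl, the C4 ketone and the C2–C3 oxirane intact.
- For it: the absolute configuration comes from a catalyst, the substrate is symmetrical, C1, C5 and C6 are set at once, and the benzoate is already in place.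
- Against it: an enantioselective Payne shift of this kind is not established. The nearest known reactions are cobalt–salen-catalysed openings of meso-oxiranes by tethered alcohols that form five- and six-membered ethers. A6 needs both oxiranes anti to the hydroxyl, whereas epoxidation of quinols is usually guided syn by it. In A7 the C2–C3 oxirane oxygen is β on both carbons, so acetate must attack C2, next to the fully substituted oxirane carbon, and not C3, which the neighbouring carbonyl activates. The ketone must also be reduced to the 4α alcohol, and the hydroxy epoxy ketone is prone to elimination.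
- Comparison: this is the shortest plan and the only catalytic asymmetric one; on concept and step count it is stronger. It places an unprecedented key step on top of three open selectivity questions. The chosen plan has a key step with close precedent, and the rest is protecting-group chemistry.

Key step: step 9

Remark on the chemistry: tributyl(iodomethyl)stannane 12 and the silylating and acylating agents are treated as purchased reagents.

## Route

Step 1
Reactants: 1 D-gulono-1,4-lactone; 2 2,2-dimethoxypropane
Product: 3 2,3:5,6-di-O-isopropylidene-D-gulono-1,4-lactone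
Conditions: 2,2-dimethoxypropane, TsOH·H2O (cat.), acetone, rt
Reagents that add atoms: 2,2-dimethoxypropane (2), COC(C)(C)OC
Why: Acid-catalysed transketalisation; only the cis-2,3-diol on the lactone ring and the terminal 5,6-diol can form dioxolanes, O4 stays in the lactone and no stereocentre is touched.

Step 2
Reactants: 3 2,3:5,6-di-O-isopropylidene-D-gulono-1,4-lactone
Product: 4 2,3-O-isopropylidene-D-gulono-1,4-lactone
Conditions: AcOH/H2O (7:3), rt
Reagents that add atoms: none
Why: Selective acetal hydrolysis; the terminal dioxolane is unhindered, whereas the ring-fused one is bicyclic and deactivated by the adjacent lactone carbonyl.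

Step 3
Reactants: 4 2,3-O-isopropylidene-D-gulono-1,4-lactone; 5 chlorotriethylsilane
Product: 6 2,3-O-isopropylidene-5,6-bis-O-(triethylsilyl)-D-gulono-1,4-lactone
Conditions: TESCl, imidazole, DMF, 0 °C → rt
Reagents that add atoms: chlorotriethylsilane (5), CC[Si](Cl)(CC)CC
Why: Silylation of the primary and the secondary hydroxyl; the same group on both is wanted because the primary one is later oxidised off selectively.

Step 4
Reactants: 6 2,3-O-isopropylidene-5,6-bis-O-(triethylsilyl)-D-gulono-1,4-lactone; 7 N,O-dimethylhydroxylamine hydrochloride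
Product: 8 N-methoxy-N-methyl-2,3-O-isopropylidene-5,6-bis-O-(triethylsilyl)-D-gulonamide (4-OH free)
Conditions: MeNHOMe·HCl, AlMe3, CH2Cl2, 0 °C → rt; aq. potassium sodium tartrate; used at once
Reagents that add atoms: N,O-dimethylhydroxylamine hydrochloride (7), CNOC.Cl
Why: Aminolysis of the lactone by the aluminium amide made in the flask; the ring opening frees O4 as the only hydroxyl and C2 is not epimerised because no enolisable carbonyl is formed under these conditions.

Step 5
Reactants: 8 N-methoxy-N-methyl-2,3-O-isopropylidene-5,6-bis-O-(triethylsilyl)-D-gulonamide; 9 tert-butyldimethylsilyl trifluoromethanesulfonate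
Product: 10 N-methoxy-N-methyl-4-O-(tert-butyldimethylsilyl)-2,3-O-isopropylidene-5,6-bis-O-(triethylsilyl)-D-gulonamide
Conditions: TBSOTf, 2,6-lutidine, CH2Cl2, −78 → 0 °C
Reagents that add atoms: tert-butyldimethylsilyl trifluoromethanesulfonate (9), CC(C)(C)[Si](C)(C)OS(=O)(=O)C(F)(F)F
Why: Silyl triflate silylation of a hindered secondary hydroxyl; trapping O4 at once also stops the hydroxy amide from closing back to the lactone.

Step 6
Reactants: 11 4-methoxybenzyl alcohol; 12 tributyl(iodomethyl)stannane
Product: 13 tributyl{[(4-methoxybenzyl)oxy]methyl}stannane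
Conditions: NaH, THF/DMF, 0 °C → rt
Reagents that add atoms: tributyl(iodomethyl)stannane (12), CCCC[Sn](CCCC)(CCCC)CI
Why: Williamson ether synthesis; the alkoxide displaces iodide at the unhindered iodomethyl carbon.

Step 7
Reactants: 13 tributyl{[(4-methoxybenzyl)oxy]methyl}stannane; 10 N-methoxy-N-methyl-4-O-(tert-butyldimethylsilyl)-2,3-O-isopropylidene-5,6-bis-O-(triethylsilyl)-D-gulonamide
Product: 15 5-O-(tert-butyldimethylsilyl)-3,4-O-isopropylidene-1-O-(4-methoxybenzyl)-6,7-bis-O-(triethylsilyl)-keto-D-gulo-hept-2-ulose, via [(4-methoxybenzyl)oxy]methyllithium 14 (not isolated)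
Conditions: 13, n-BuLi, THF, −78 °C; then 10, −78 °C; aq. NH4Cl
Reagents that add atoms: stannane 13 (source of the PMBOCH2 unit), CCCC[Sn](CCCC)(CCCC)COCc1ccc(OC)cc1
Why: Tin–lithium exchange gives the α-alkoxymethyllithium, which adds once to the N-methoxy-N-methylamide; the chelated tetrahedral adduct collapses to the ketone only on work-up, so there is no over-addition and no enolisation next to the dioxolane.

Step 8
Reactants: 15 5-O-(tert-butyldimethylsilyl)-3,4-O-isopropylidene-1-O-(4-methoxybenzyl)-6,7-bis-O-(triethylsilyl)-keto-D-gulo-hept-2-ulose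
Product: 16 3-O-(tert-butyldimethylsilyl)-4,5-O-isopropylidene-7-O-(4-methoxybenzyl)-2-O-(triethylsilyl)-aldehydo-L-gluco-heptos-6-ulose (keto-aldehyde: ring C2 aldehyde and C1 ketone)
Conditions: (COCl)2, DMSO, CH2Cl2, −78 → −40 °C; then Et3N, −78 → −20 °C
Reagents that add atoms: none
Why: Swern oxidation applied directly to a primary triethylsilyl ether; chlorodimethylsulfonium chloride cleaves the unhindered primary Si–O bond, the alkoxysulfonium salt gives the aldehyde with the amine, and the secondary TES and TBS ethers are too hindered to react, while the low temperature protects the two α-oxygenated carbonyl centres from epimerisation.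

Step 9
Reactants: 16 keto-aldehyde (ring C2 aldehyde; C1 ketone; 3-OTES; 4-OTBS; 5,6-O-isopropylidene; 7-OPMB)
Product: 17 (1α,2α,3β,4α,5β,6β)-4-(tert-butyldimethylsilyloxy)-5,6-(isopropylidenedioxy)-1-[(4-methoxybenzyloxy)methyl]-3-(triethylsilyloxy)cyclohexane-1,2-diol
Conditions: SmI2 (3 equiv), t-BuOH (3 equiv), THF, −78 °C → rt
Reagents that add atoms: none
Why: SmI2 (divalent samarium) transfers one electron to the aldehyde, the more easily reduced carbonyl, and the ketyl stays bound to trivalent samarium, which also binds the ketone oxygen. The ketyl carbon C2 then adds to the ketone carbon C1 through a metal-bridged chair (6-exo-trig closure of the carbocycle onto the C1=O bond), a second electron reduces the oxygen-centred radical, and tert-butanol protonates the samarium diolate. The closest known reaction type is the SmI2-promoted pinacol carbocyclisation of carbohydrate-derived 1,6-dicarbonyl compounds, keto-aldehydes included. The samarium bridge holds O1 and O2 on the same face, which sets the cis relationship of the two new centres. The configuration at C2 is controlled by the C3 silyloxy group, because the ketyl oxygen goes anti to it to avoid steric and dipolar repulsion; the configuration at C1 is controlled in the same way by the C6 dioxolane oxygen. O3 and O6 are both β, so the two effects point to the α face and reinforce each other, and in the resulting chair only O1 and O6 are axial while C7, O2, O3, O4 and O5 are equatorial. The step needs coupling to win over cleavage of the C–O bonds α to the ketone and over simple reduction of the aldehyde; the cis-dioxolane on C5/C6 holds the two carbonyls close, so the ketyl is trapped fast, and the low temperature with tert-butanol as the only proton source disfavours the side paths.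

Step 10
Reactants: 17 cyclitol diol (3-OTES; 4-OTBS)
Product: 18 (1α,2α,3β,4α,5β,6β)-4-(tert-butyldimethylsilyloxy)-5,6-(isopropylidenedioxy)-1-[(4-methoxybenzyloxy)methyl]cyclohexane-1,2,3-triol
Conditions: HF·pyridine, pyridine, THF, 0 °C
Reagents that add atoms: none
Why: Selective desilylation; a secondary TES ether is cleaved by buffered HF much faster than the hindered secondary TBS ether, and the acetonide and PMB ether are inert to it.

Step 11
Reactants: 18 triol; 19 acetic anhydride
Product: 20 (1α,2α,3β,4α,5β,6β)-2,3-diacetoxy-4-(tert-butyldimethylsilyloxy)-5,6-(isopropylidenedioxy)-1-[(4-methoxybenzyloxy)methyl]cyclohexan-1-ol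
Conditions: Ac2O, pyridine, DMAP (cat.), CH2Cl2, 0 °C → rt
Reagents that add atoms: acetic anhydride (19), CC(=O)OC(C)=O
Why: Acylation of the two secondary hydroxyls; the tertiary, axial C1 hydroxyl between C7 and two ring substituents does not react under these mild conditions.

Step 12
Reactants: 20 diacetate PMB ether
Product: 21 (1α,2α,3β,4α,5β,6β)-2,3-diacetoxy-4-(tert-butyldimethylsilyloxy)-1-(hydroxymethyl)-5,6-(isopropylidenedioxy)cyclohexan-1-ol
Conditions: DDQ, CH2Cl2/pH 7 buffer (NaH2PO4/Na2HPO4), 0 °C → rt
Reagents that add atoms: none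
Why: Oxidative cleavage of the electron-rich benzyl ether by hydride abstraction and hydrolysis of the oxocarbenium ion; the aqueous phase intercepts the cation before the neighbouring tertiary hydroxyl can, and esters, silyl ether and acetonide are untouched.

Step 13
Reactants: 21 C7 alcohol; 22 benzoyl chloride
Product: 23 [(1α,2α,3β,4α,5β,6β)-2,3-diacetoxy-4-(tert-butyldimethylsilyloxy)-1-hydroxy-5,6-(isopropylidenedioxy)cyclohexyl]methyl benzoate
Conditions: BzCl, pyridine, CH2Cl2, 0 °C
Reagents that add atoms: benzoyl chloride (22), O=C(Cl)c1ccccc1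
Why: Acylation of the primary hydroxyl in the presence of the tertiary one, which is much slower to react.

Step 14
Reactants: 23 benzoate acetonide
Product: 24 [(1α,2α,3β,4α,5β,6β)-2,3-diacetoxy-4-(tert-butyldimethylsilyloxy)-1,5,6-trihydroxycyclohexyl]methyl benzoate
Conditions: TFA/H2O (9:1), CH2Cl2, 0 °C, stopped at full conversion
Reagents that add atoms: none
Why: Acid hydrolysis of the cis-fused dioxolane; the TBS ether is secondary and flanked on both sides, so it is expected to hydrolyse more slowly than the acetal, and the esters are stable to short acid exposure.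

Step 15
Reactants: 24 C1,C5,C6-triol; 25 thionyl chloride; 26 sodium periodate
Product: 28 5β,6β-cyclic sulfate of 24 (1α-OH free), via 5β,6β-cyclic sulfite 27 (not isolated)
Conditions: SOCl2, Et3N, CH2Cl2, 0 °C; then RuCl3·xH2O (cat.), NaIO4, MeCN/CCl4/H2O, 0 °C
Reagents that add atoms: thionyl chloride (25), O=S(Cl)Cl; sodium periodate (26), [Na+].[O-]I(=O)(=O)=O
Why: Cyclic sulfite formation and oxidation to the cyclic sulfate by RuO4 made in the flask; only the cis-5,6-diol can bridge, because O1 and O6 are trans-diaxial, and the tertiary hydroxyl is not oxidised.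

Step 16
Reactants: 28 5β,6β-cyclic sulfate
Product: 30 [(1S,2R,3R,4R,5S,6S)-2,3-diacetoxy-4-(tert-butyldimethylsilyloxy)-5-hydroxy-7-oxabicyclo[4.1.0]heptan-1-yl]methyl benzoate, via epoxy sulfate monoester salt 29 (not isolated)
Conditions: DBU, THF, 0 °C → rt; then H2SO4, H2O (1 equiv), THF, rt
Reagents that add atoms: none
Why: Intramolecular opening of a cyclic sulfate by a neighbouring alkoxide (3-exo-tet) followed by acid hydrolysis of the sulfate monoester at sulfur; O1 (axial, α) attacks C6 from the back of the axial C6–O bond, which inverts C6 and places the oxirane on the α face, and the O5 configuration is kept because the S–O bond, not the C–O bond, is broken.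

Step 17
Reactants: 30 silylated epoxy alcohol
Product: 31 [(1S,2R,3S,4R,5R,6S)-2,3-diacetoxy-4,5-dihydroxy-7-oxabicyclo[4.1.0]heptan-1-yl]methyl benzoate (target)
Conditions: HF·pyridine, THF, 0 °C → rt
Reagents that add atoms: none
Why: Fluoride-mediated desilylation under mildly acidic conditions, which avoids the base-induced migration of the C3 acetate to the freed C4 hydroxyl and leaves the oxirane, flanked by three acyloxy-bearing carbons, intact.

## Compound list

1 | D-gulono-1,4-lactone | OC[C@@H](O)[C@@H]1OC(=O)[C@H](O)[C@@H]1O | starting material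
2 | 2,2-dimethoxypropane | COC(C)(C)OC | starting material
3 | 2,3:5,6-di-O-isopropylidene-D-gulono-1,4-lactone | CC1(C)OC[C@@H](O1)[C@@H]1OC(=O)[C@@H]2OC(C)(C)O[C@H]12 | intermediate
4 | 2,3-O-isopropylidene-D-gulono-1,4-lactone | OC[C@@H](O)[C@@H]1OC(=O)[C@@H]2OC(C)(C)O[C@H]12 | intermediate
5 | chlorotriethylsilane | CC[Si](Cl)(CC)CC | starting material
6 | 2,3-O-isopropylidene-5,6-bis-O-(triethylsilyl)-D-gulono-1,4-lactone | CC[Si](CC)(CC)OC[C@@H](O[Si](CC)(CC)CC)[C@@H]1OC(=O)[C@@H]2OC(C)(C)O[C@H]12 | intermediate
7 | N,O-dimethylhydroxylamine hydrochloride | CNOC.Cl | starting material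
8 | N-methoxy-N-methyl-2,3-O-isopropylidene-5,6-bis-O-(triethylsilyl)-D-gulonamide | CON(C)C(=O)[C@@H]1OC(C)(C)O[C@@H]1[C@@H](O)[C@@H](CO[Si](CC)(CC)CC)O[Si](CC)(CC)CC | intermediate
9 | tert-butyldimethylsilyl trifluoromethanesulfonate | CC(C)(C)[Si](C)(C)OS(=O)(=O)C(F)(F)F | starting material
10 | N-methoxy-N-methyl-4-O-(tert-butyldimethylsilyl)-2,3-O-isopropylidene-5,6-bis-O-(triethylsilyl)-D-gulonamide | CON(C)C(=O)[C@@H]1OC(C)(C)O[C@@H]1[C@@H](O[Si](C)(C)C(C)(C)C)[C@@H](CO[Si](CC)(CC)CC)O[Si](CC)(CC)CC | intermediate
11 | 4-methoxybenzyl alcohol | COc1ccc(CO)cc1 | starting material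
12 | tributyl(iodomethyl)stannane | CCCC[Sn](CCCC)(CCCC)CI | starting material
13 | tributyl{[(4-methoxybenzyl)oxy]methyl}stannane | CCCC[Sn](CCCC)(CCCC)COCc1ccc(OC)cc1 | intermediate
14 | [(4-methoxybenzyl)oxy]methyllithium | [Li]COCc1ccc(OC)cc1 | intermediate
15 | 5-O-(tert-butyldimethylsilyl)-3,4-O-isopropylidene-1-O-(4-methoxybenzyl)-6,7-bis-O-(triethylsilyl)-keto-D-gulo-hept-2-ulose | COc1ccc(COCC(=O)[C@@H]2OC(C)(C)O[C@@H]2[C@@H](O[Si](C)(C)C(C)(C)C)[C@@H](CO[Si](CC)(CC)CC)O[Si](CC)(CC)CC)cc1 | intermediate
16 | 3-O-(tert-butyldimethylsilyl)-4,5-O-isopropylidene-7-O-(4-methoxybenzyl)-2-O-(triethylsilyl)-aldehydo-L-gluco-heptos-6-ulose | O=C[C@@H](O[Si](CC)(CC)CC)[C@H](O[Si](C)(C)C(C)(C)C)[C@H]1OC(C)(C)O[C@H]1C(=O)COCc1ccc(OC)cc1 | intermediate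
17 | (1α,2α,3β,4α,5β,6β)-4-(tert-butyldimethylsilyloxy)-5,6-(isopropylidenedioxy)-1-[(4-methoxybenzyloxy)methyl]-3-(triethylsilyloxy)cyclohexane-1,2-diol | CC[Si](CC)(CC)O[C@H]1[C@H](O[Si](C)(C)C(C)(C)C)[C@H]2OC(C)(C)O[C@H]2[C@@](O)(COCc2ccc(OC)cc2)[C@@H]1O | intermediate
18 | (1α,2α,3β,4α,5β,6β)-4-(tert-butyldimethylsilyloxy)-5,6-(isopropylidenedioxy)-1-[(4-methoxybenzyloxy)methyl]cyclohexane-1,2,3-triol | O[C@H]1[C@H](O[Si](C)(C)C(C)(C)C)[C@H]2OC(C)(C)O[C@H]2[C@@](O)(COCc2ccc(OC)cc2)[C@@H]1O | intermediate
19 | acetic anhydride | CC(=O)OC(C)=O | starting material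
20 | (1α,2α,3β,4α,5β,6β)-2,3-diacetoxy-4-(tert-butyldimethylsilyloxy)-5,6-(isopropylidenedioxy)-1-[(4-methoxybenzyloxy)methyl]cyclohexan-1-ol | CC(=O)O[C@H]1[C@H](O[Si](C)(C)C(C)(C)C)[C@H]2OC(C)(C)O[C@H]2[C@@](O)(COCc2ccc(OC)cc2)[C@@H]1OC(C)=O | intermediate
21 | (1α,2α,3β,4α,5β,6β)-2,3-diacetoxy-4-(tert-butyldimethylsilyloxy)-1-(hydroxymethyl)-5,6-(isopropylidenedioxy)cyclohexan-1-ol | CC(=O)O[C@H]1[C@H](O[Si](C)(C)C(C)(C)C)[C@H]2OC(C)(C)O[C@H]2[C@@](O)(CO)[C@@H]1OC(C)=O | intermediate
22 | benzoyl chloride | O=C(Cl)c1ccccc1 | starting material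
23 | [(1α,2α,3β,4α,5β,6β)-2,3-diacetoxy-4-(tert-butyldimethylsilyloxy)-1-hydroxy-5,6-(isopropylidenedioxy)cyclohexyl]methyl benzoate | CC(=O)O[C@H]1[C@H](O[Si](C)(C)C(C)(C)C)[C@H]2OC(C)(C)O[C@H]2[C@@](O)(COC(=O)c2ccccc2)[C@@H]1OC(C)=O | intermediate
24 | [(1α,2α,3β,4α,5β,6β)-2,3-diacetoxy-4-(tert-butyldimethylsilyloxy)-1,5,6-trihydroxycyclohexyl]methyl benzoate | CC(=O)O[C@H]1[C@H](O[Si](C)(C)C(C)(C)C)[C@@H](O)[C@@H](O)[C@@](O)(COC(=O)c2ccccc2)[C@@H]1OC(C)=O | intermediate
25 | thionyl chloride | O=S(Cl)Cl | starting material
26 | sodium periodate | [Na+].[O-]I(=O)(=O)=O | starting material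
27 | 5β,6β-cyclic sulfite of 24 (both configurations at sulfur) | CC(=O)O[C@H]1[C@H](O[Si](C)(C)C(C)(C)C)[C@H]2OS(=O)O[C@H]2[C@@](O)(COC(=O)c2ccccc2)[C@@H]1OC(C)=O | intermediate
28 | 5β,6β-cyclic sulfate of 24 | CC(=O)O[C@H]1[C@H](O[Si](C)(C)C(C)(C)C)[C@H]2OS(=O)(=O)O[C@H]2[C@@](O)(COC(=O)c2ccccc2)[C@@H]1OC(C)=O | intermediate
29 | 1,8-diazabicyclo[5.4.0]undec-7-enium salt of the 5β-sulfate monoester of 30 | CC(=O)O[C@H]1[C@H](O[Si](C)(C)C(C)(C)C)[C@@H](OS(=O)(=O)[O-])[C@@H]2O[C@]2(COC(=O)c2ccccc2)[C@@H]1OC(C)=O.C1CCC2=[NH+]CCCN2CC1 | intermediate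
30 | [(1S,2R,3R,4R,5S,6S)-2,3-diacetoxy-4-(tert-butyldimethylsilyloxy)-5-hydroxy-7-oxabicyclo[4.1.0]heptan-1-yl]methyl benzoate | CC(=O)O[C@H]1[C@H](O[Si](C)(C)C(C)(C)C)[C@@H](O)[C@@H]2O[C@]2(COC(=O)c2ccccc2)[C@@H]1OC(C)=O | intermediate
31 | [(1S,2R,3S,4R,5R,6S)-2,3-diacetoxy-4,5-dihydroxy-7-oxabicyclo[4.1.0]heptan-1-yl]methyl benzoate | CC(=O)O[C@H]1[C@H](O)[C@@H](O)[C@@H]2O[C@]2(COC(=O)c2ccccc2)[C@@H]1OC(C)=O | target

## Step count and least certain steps

Total: 17 steps. Longest linear sequence: 16 steps from D-gulono-1,4-lactone (steps 1 to 5 and 7 to 17); step 6 is a one-step side branch.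

**Step 9 (key step).** The most likely failures are poor facial selectivity (a diol on the β face or a trans-diol), reductive cleavage of a C–O bond α to the ketone before the ketyl adds, or reduction of the aldehyde without coupling. The fallback forms the C1–C2 bond as an alkene and adds the two oxygens afterwards. It sets out from 16. Both carbonyls are methylenated (Ph3PCH3Br, KN(SiMe3)2, THF, −78 → 0 °C) to the 1,7-diene F1. Ring-closing metathesis with the second-generation Grubbs catalyst RuCl2(H2IMes)(PCy3)(=CHPh) in CH2Cl2 gives the cyclohexene F2 with the C1=C2 double bond. Dihydroxylation with OsO4 (cat.) and N-methylmorpholine N-oxide should then add to the face anti to the two allylic oxygens on C3 and C6, both β, and so return to 17.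

**Step 4.** The hydroxy amide may close back to the lactone on standing, and a triethylsilyl group may be lost or may shift to O4 in the presence of the aluminium reagents. The fallback changes the order of events and sets out from 3. Aminolysis of 3 (MeNHOMe·HCl, AlMe3) gives the 4-hydroxy diacetonide amide F3. Silylation with TBSOTf and 2,6-lutidine gives its TBS ether F4. Hydrolysis of the terminal dioxolane (aq. AcOH, rt) gives the 5,6-diol F5, and TESCl with imidazole silylates both hydroxyls, which comes back to the route at 10.

**Step 8.** The primary Si–O bond may be cleaved incompletely, or the α-oxygenated carbon next to the aldehyde or the ketone may epimerise during the amine stage. The fallback separates the two events and sets out from 15. The primary TES ether is removed selectively (HF·pyridine, pyridine, THF, −20 °C) to give the primary alcohol F6. Dess–Martin periodinane with NaHCO3 in CH2Cl2, which needs no amine base, then oxidises it to 16.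

**Step 14.** The O4 silyl ether may be lost together with the acetonide, so that O4 is no longer set apart from O5 and O6, or an acyl group may migrate in acid. The fallback replaces the silyl ether by an acid-stable ester that a neutral reagent removes, and sets out from 23.
- HF·pyridine gives the C4 alcohol F7.
- Levulinic acid, DCC and DMAP give the 4-O-levulinate F8.
- Aqueous TFA, which can now be used freely, gives the 5,6-diol F9.
- SOCl2/Et3N followed by RuCl3·xH2O (cat.)/NaIO4 gives the cyclic sulfate F10.
- DBU followed by H2SO4/H2O in THF gives the epoxy alcohol F11.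
- Hydrazine acetate in pyridine/AcOH removes the levulinate without touching acetates or benzoate, and the sequence comes back at 31.

**Step 16.** The new oxirane may be opened, or the silyl ether lost, during the acid hydrolysis of the sulfate monoester. Before ring closure the C1 alkoxide may also attack the neighbouring ester carbonyls and move acyl groups. The fallback closes the oxirane under neutral conditions and sets out from 24. The equatorial C5 hydroxyl is silylated selectively (TESCl, imidazole, CH2Cl2, −20 °C) to give the 5-O-TES ether F12. Mitsunobu cyclodehydration of the trans-diaxial C1/C6 diol (PPh3, DIAD, toluene, warm) gives the bis-silylated oxirane F13; the oxyphosphonium group on the secondary O6 is displaced by the tertiary O1 with inversion at C6. HF·pyridine then removes both silyl groups and comes back at 31.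

## Further compounds

F1 | step 9 | (3R,4R)-configured 1,7-diene from double methylenation of 16 (C2 vinyl, C1 1,1-disubstituted alkene; 3-OTES, 4-OTBS, 5,6-O-isopropylidene, 7-OPMB) | C=C[C@@H](O[Si](CC)(CC)CC)[C@H](O[Si](C)(C)C(C)(C)C)[C@H]1OC(C)(C)O[C@H]1C(=C)COCc1ccc(OC)cc1
F2 | step 9 | (3β,4α,5β,6β)-4-(tert-butyldimethylsilyloxy)-5,6-(isopropylidenedioxy)-1-[(4-methoxybenzyloxy)methyl]-3-(triethylsilyloxy)cyclohex-1-ene | CC[Si](CC)(CC)O[C@H]1[C@H](O[Si](C)(C)C(C)(C)C)[C@H]2OC(C)(C)O[C@H]2C(COCc2ccc(OC)cc2)=C1
F3 | step 4 | N-methoxy-N-methyl-2,3:5,6-di-O-isopropylidene-D-gulonamide | CON(C)C(=O)[C@@H]1OC(C)(C)O[C@@H]1[C@@H](O)[C@H]1COC(C)(C)O1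
F4 | step 4 | N-methoxy-N-methyl-4-O-(tert-butyldimethylsilyl)-2,3:5,6-di-O-isopropylidene-D-gulonamide | CON(C)C(=O)[C@@H]1OC(C)(C)O[C@@H]1[C@@H](O[Si](C)(C)C(C)(C)C)[C@H]1COC(C)(C)O1
F5 | step 4 | N-methoxy-N-methyl-4-O-(tert-butyldimethylsilyl)-2,3-O-isopropylidene-D-gulonamide | CON(C)C(=O)[C@@H]1OC(C)(C)O[C@@H]1[C@@H](O[Si](C)(C)C(C)(C)C)[C@@H](CO)O
F6 | step 8 | 5-O-(tert-butyldimethylsilyl)-3,4-O-isopropylidene-1-O-(4-methoxybenzyl)-6-O-(triethylsilyl)-keto-D-gulo-hept-2-ulose | COc1ccc(COCC(=O)[C@@H]2OC(C)(C)O[C@@H]2[C@@H](O[Si](C)(C)C(C)(C)C)[C@@H](CO)O[Si](CC)(CC)CC)cc1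
F7 | step 14 | [(1α,2α,3β,4α,5β,6β)-2,3-diacetoxy-1,4-dihydroxy-5,6-(isopropylidenedioxy)cyclohexyl]methyl benzoate | CC(=O)O[C@H]1[C@H](O)[C@H]2OC(C)(C)O[C@H]2[C@@](O)(COC(=O)c2ccccc2)[C@@H]1OC(C)=O
F8 | step 14 | 4-O-levulinate of F7 | CC(=O)O[C@H]1[C@H](OC(=O)CCC(C)=O)[C@H]2OC(C)(C)O[C@H]2[C@@](O)(COC(=O)c2ccccc2)[C@@H]1OC(C)=O
F9 | step 14 | [(1α,2α,3β,4α,5β,6β)-2,3-diacetoxy-1,5,6-trihydroxy-4-(4-oxopentanoyloxy)cyclohexyl]methyl benzoate | CC(=O)O[C@H]1[C@H](OC(=O)CCC(C)=O)[C@@H](O)[C@@H](O)[C@@](O)(COC(=O)c2ccccc2)[C@@H]1OC(C)=O
F10 | step 14 | 5β,6β-cyclic sulfate of F9 | CC(=O)O[C@H]1[C@H](OC(=O)CCC(C)=O)[C@H]2OS(=O)(=O)O[C@H]2[C@@](O)(COC(=O)c2ccccc2)[C@@H]1OC(C)=O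
F11 | step 14 | [(1S,2R,3S,4R,5R,6S)-2,3-diacetoxy-5-hydroxy-4-(4-oxopentanoyloxy)-7-oxabicyclo[4.1.0]heptan-1-yl]methyl benzoate | CC(=O)O[C@H]1[C@H](OC(=O)CCC(C)=O)[C@@H](O)[C@@H]2O[C@]2(COC(=O)c2ccccc2)[C@@H]1OC(C)=O
F12 | step 16 | [(1α,2α,3β,4α,5β,6β)-2,3-diacetoxy-4-(tert-butyldimethylsilyloxy)-1,6-dihydroxy-5-(triethylsilyloxy)cyclohexyl]methyl benzoate | CC(=O)O[C@H]1[C@H](O[Si](C)(C)C(C)(C)C)[C@@H](O[Si](CC)(CC)CC)[C@@H](O)[C@@](O)(COC(=O)c2ccccc2)[C@@H]1OC(C)=O
F13 | step 16 | 5-O-triethylsilyl ether of 30 | CC(=O)O[C@H]1[C@H](O[Si](C)(C)C(C)(C)C)[C@@H](O[Si](CC)(CC)CC)[C@@H]2O[C@]2(COC(=O)c2ccccc2)[C@@H]1OC(C)=O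
A1 | alternative 1 | benzoic acid | O=C(O)c1ccccc1
A2 | alternative 1 | (1S,2R)-1,2-dihydroxycyclohexa-3,5-diene-1-carboxylic acid | C1=CC=C[C@@](O)(C(=O)O)[C@@H]1O
A3 | alternative 2 | [trans-5,6-diacetoxycyclohexa-1,3-dien-1-yl]methyl benzoate with the C2 and C3 configuration of the target | CC(=O)O[C@H]1C=CC=C(COC(=O)c2ccccc2)[C@@H]1OC(C)=O
A4 | alternative 2 | C1,C4 endoperoxide with C5=C6 alkene (2,3-dioxabicyclo[2.2.2]oct-5-ene diacetate benzoate) | CC(=O)O[C@H]1[C@H]2C=C[C@](COC(=O)c3ccccc3)(OO2)[C@@H]1OC(C)=O
A5 | alternative 2 | syn-bis-oxirane with α oxiranes on C1–C6 and C4–C5 | CC(=O)O[C@H]1[C@@H]2O[C@@H]2[C@@H]2O[C@]2(COC(=O)c2ccccc2)[C@@H]1OC(C)=O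
A6 | alternative 3 | meso-(1-hydroxy-4-oxo-2,3:5,6-diepoxycyclohexyl)methyl benzoate, both oxiranes anti to the hydroxyl | O=C1[C@@H]2O[C@@H]2[C@](O)(COC(=O)c2ccccc2)[C@@H]2O[C@H]12
A7 | alternative 3 | C1–C6 oxirane with C5 hydroxyl, C4 ketone and C2–C3 oxirane | O1[C@H]2C(=O)[C@@H](O)[C@@H]3O[C@]3(COC(=O)c3ccccc3)[C@@H]12
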